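**What to watch.** The step to watch in this flask is a slow one: target turning into over-reaction product while you wait for the starting material to finish.

| flask | starting material | gas phase | catalyst | remark | time |
|---|---|---|---|---|---|
| dawn | 0.050 M | 6 mM (held) | 11 mol% | the very flask that is asked about, followed so far |  |
| spring | 0.10 M | 6 mM (held) | 11 mol% | run made earlier |  |
| flask | 0.050 M | 6.0 mM (held) | 11 mol% |  | 6.0 min |

| run | time / min | target / % |
|---|---|---|
| dawn | 0.250 | 15.1 |
| dawn | 0.500 | 30.0 |
| dawn | 1.33 | 62.1 |
| dawn | 3.00 | 75.4 |
| spring | 0.200 | 10.8 |
| spring | 0.417 | 23.4 |
| spring | 1.00 | 51.0 |
| spring | 2.50 | 78.0 |

(each reading ± 1 percentage point)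

- at the start none of the gas is dissolved
- steps that have been proposed: gas phase <-> dissolved gas; starting material + dissolved gas + catalyst -> catalyst + target; dissolved gas + catalyst + target -> catalyst + over-reaction product

- beta: doubling the transfer coefficient of the gas phase, all else as stated
- gamma: doubling the saturation concentration of gas phase, all else as stated
- zeta: doubling the amount of catalyst, all else as stated

- how much target there is at 6.0 min, in percent of the starting material charged
- the change that raises the amount of target at 6.0 min, in percent of the starting material charged most ("none" if none brings more than 2 percentage points) (beta / gamma / zeta / none)
- amount of target at 6.0 min, in percent of the starting material charged, after zeta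

**First instants.** None of the gas is dissolved yet, so you see the pace build. But both proposed steps use the same dissolved gas and the same catalyst, so these set one shared clock. Read target against x, the fraction of starting material left, and the clock drops out: target = (x^s − x)/(1 − s).

**The middle.** Target peaks where making equals loss, at x = s times target. With equal constants the peak would stand at 36.8%. The top readings, 75.4% in dawn and 78.0% in spring, average 76.7%. The peak formula, with the logarithm of 1/s taken near 2.3, gives 0.103 for the selectivity factor, the constant of the step that spends target divided by the constant of the step that makes it.

**The end.** Dawn's reading at 3.00 min stands near the peak, and I take it to be at or past the top, where x is no more than s times target, so I use 7.80% as an upper mark for x there. The same pace for the same time again squares x, which gives target 65.1% at 6.0 min. I commit to that figure or somewhat less, since x at 3.00 min was taken as an upper mark and the gas filled slowly at first. Zeta, read as double pace, gives 39.0%. Faster chemistry past the peak lowers target, so I choose none.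

**The forecast.** It says 60%, none and 34%, which is lower than my figures: “Every change speeds the chemistry and pushes further past the peak”.

**The flask.** It gives 53.2%, and after zeta 26.8%. The changes bring −3.7 percentage points for beta, −30 points for gamma and −26 points for zeta, so the answer is none.

    gas phase ⇌ dissolved gas, rate k1*(csat - [dissolved gas]) (kL = 0.217 s⁻¹)
    starting material + dissolved gas + catalyst → catalyst + target (k = 742 M⁻² s⁻¹)
    dissolved gas + catalyst + target → catalyst + over-reaction product (k = 74.5 M⁻² s⁻¹)

Starting material stood at 0.0657% at 6.00 min, less than the 0.608% of my even pace. Put into the rule, that x gives target 52.3%, against 53.2% in the flask. The neighbouring flask, read at 1.50 min, holds 25.6% starting material, for which the rule gives 68.3%, and its target stands at 68.5%.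

The runs stem from a simulated flask with made-up constants; noise was put on by code.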